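**Assumptions**
- The SMILES reads as (2S,4R)-5,7-dimethoxy-8-prenylflavan-4-ol. This is the 2,4-trans isomer, with 2-Ph equatorial and 4-OH pseudo-axial.
- The (Sa,Sc,Sc) phosphoramidite in Step 3 is assumed to give the (S)-ether. I could not confirm the sense of induction. It would be checked on the first run, for example by correlating alcohol 9 with material from the Step 3 fallback. If the sense is opposite, the equally available (Ra,Rc,Rc) ligand is used.

## Retrosynthetic overview
1. The chalcone → flavanone → hydride route is avoided, because hydride reduction gives the wrong (2,4-cis) alcohol.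
2. Key disconnection C4–C4a: ring-closing Friedel–Crafts hydroxyalkylation of an (S)-β-aryloxy aldehyde. It forms the pyran ring and the C4 carbinol in one step, with C2 controlling C4.
3. The aldehyde comes from the vinyl group of a branched allyl aryl ether (chemoselective hydroboration–oxidation, then alcohol oxidation).
4. Disconnection O1–C2: Ir-catalysed enantioselective allylic etherification of the phenoxide with cinnamyl carbonate sets C2.
5. The phenol comes from ortho C-prenylation of 3,5-dimethoxyphenol. Rings A and B are bought, and the pyran ring C is the only ring formed, in the last step.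

## Route

**Step 1**
Reactants: 1 (3,5-dimethoxyphenol), 2 (prenyl bromide)
Product: 3, 3,5-dimethoxy-2-(3-methylbut-2-en-1-yl)phenol
Conditions: NaH (1.05 equiv), PhMe, 0 °C; then 2 (1.0 equiv), rt
Reagents that add atoms: prenyl bromide (2), CC(C)=CCBr
Why: Ortho-selective phenoxide C-alkylation works here because the tight sodium ion pair in a non-polar solvent delivers the allylic bromide (SN2) to the ortho carbon, the two ortho sites of 1 are equivalent, O-, para- and di-prenyl by-products are separable, and no stereocentre forms.

**Step 2**
Reactants: 4 ((E)-cinnamyl alcohol), 5 (methyl chloroformate)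
Product: 6, (E)-cinnamyl methyl carbonate
Conditions: ClCO2Me, pyridine, CH2Cl2, 0 °C → rt
Reagents that add atoms: methyl chloroformate (5), COC(=O)Cl
Why: This is routine O-acylation (carbonate formation) of a primary allylic alcohol, and alkene geometry is retained.

**Step 3**
Reactants: 3 (as lithium phenoxide, 1.5–2 equiv, excess recovered), 6
Product: 7, (S)-1,5-dimethoxy-2-(3-methylbut-2-en-1-yl)-3-[(1-phenylprop-2-en-1-yl)oxy]benzene
Conditions: 3, n-BuLi, THF, 0 °C; then 6, [Ir(cod)Cl]2 (2 mol %), (Sa,Sc,Sc)-BINOL bis(1-phenylethyl)amine phosphoramidite (4 mol %), THF, rt → 50 °C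
Reagents that add atoms: cinnamyl methyl carbonate (6), COC(=O)OC/C=C/c1ccccc1 (supplies the C9H9 unit)
Why: In this Ir-catalysed asymmetric allylic etherification (cyclometalated Ir–phosphoramidite), the aryloxide oxygen attacks the substituted terminus of the π-cinnamyl-Ir outer-sphere to give the branched ether, and the ligand fixes the allyl face and so sets C2 as S (I expect roughly ≥90% ee and b:l ≥ 9:1, with mono-ortho-substituted phenoxides tolerated), while the trisubstituted prenyl alkene is inert.

**Step 4**
Reactants: 7
Product: 9, (S)-3-[3,5-dimethoxy-2-(3-methylbut-2-en-1-yl)phenoxy]-3-phenylpropan-1-ol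
Conditions: 9-BBN (1.2 equiv), THF, 0 °C → rt; then 30% H2O2, 3 M NaOH, 0 °C
Reagents that add atoms: hydrogen peroxide (8), OO (supplies the hydroxyl O)
Why: In this Brown hydroboration–oxidation, 9-BBN adds anti-Markovnikov to the monosubstituted vinyl group far faster than to the trisubstituted prenyl alkene, boron ends γ to the aryloxy group so no β-elimination occurs, and C2 is untouched.

**Step 5**
Reactants: 9
Product: 10, (S)-3-[3,5-dimethoxy-2-(3-methylbut-2-en-1-yl)phenoxy]-3-phenylpropanal
Conditions: DMP, NaHCO3, CH2Cl2, 0 °C → rt; short filtration, used at once
Reagents that add atoms: none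
Why: Buffered Dess–Martin oxidation stops at the aldehyde, tolerates the electron-rich arene and the prenyl group, and uses no amine base that could trigger E1cB loss of aryloxide (retro-oxa-Michael), so C2 keeps its configuration.

**Step 6 (key step)**
Reactants: 10
Product: 11, (2S,4R)-5,7-dimethoxy-8-(3-methylbut-2-en-1-yl)-2-phenyl-3,4-dihydro-2H-chromen-4-ol (target)
Conditions: Me2AlCl (1.5 equiv), CH2Cl2 (0.01 M), −78 → −40 °C; Et3N/MeOH quench at low temperature, aq Rochelle salt; Et3N-deactivated SiO2
Reagents that add atoms: none (isomerisation, C22H26O4 → C22H26O4)
Why: Proposed new method: the Al-activated aldehyde is attacked by the only free carbon ortho to O1 (ortho/para to three O-donors, the other ortho site being blocked by prenyl) through a chair-like six-membered transition state with the C2 phenyl equatorial, and because the addition is likely reversible the selectivity is expressed at re-aromatisation, where the bulky O–Al group takes the pseudo-axial position to avoid peri (A1,3) strain with the flanking 5-OMe and so gives the 2,4-trans (4R) alkoxide, which is also the isomer expected from axial capture in 5,7-dioxygenated flavan-4-yl systems (compare the mild-acid epimerisation of borohydride-derived 3,4-trans leucoanthocyanidins to the 4-axial 3,4-cis isomers), while loss of CH4 turns the acidic alcohol–Lewis acid complex into an inert aluminium alkoxide so that C4 does not ionise and the prenyl group is not protonated; the closest known reaction types are Me2AlCl-promoted (proton-scavenging) aldehyde ene/Prins cyclisations and intramolecular Friedel–Crafts hydroxyalkylation of 3-aryloxypropanals to chroman-4-ols.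

## Compound list
| No. | Name | SMILES | Role |
|---|---|---|---|
| 1 | 3,5-dimethoxyphenol | COc1cc(O)cc(OC)c1 | starting material |
| 2 | prenyl bromide (1-bromo-3-methylbut-2-ene) | CC(C)=CCBr | starting material |
| 3 | 3,5-dimethoxy-2-(3-methylbut-2-en-1-yl)phenol | COc1cc(O)c(CC=C(C)C)c(OC)c1 | intermediate |
| 4 | (E)-cinnamyl alcohol | OC/C=C/c1ccccc1 | starting material |
| 5 | methyl chloroformate | COC(=O)Cl | starting material |
| 6 | (E)-cinnamyl methyl carbonate | COC(=O)OC/C=C/c1ccccc1 | intermediate |
| 7 | (S)-1,5-dimethoxy-2-prenyl-3-[(1-phenylprop-2-en-1-yl)oxy]benzene | COc1cc(OC)c(CC=C(C)C)c(O[C@H](c2ccccc2)C=C)c1 | intermediate |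
| 8 | hydrogen peroxide | OO | starting material (reagent, O source) |
| 9 | (S)-3-(3,5-dimethoxy-2-prenylphenoxy)-3-phenylpropan-1-ol | COc1cc(OC)c(CC=C(C)C)c(O[C@H](c2ccccc2)CCO)c1 | intermediate |
| 10 | (S)-3-(3,5-dimethoxy-2-prenylphenoxy)-3-phenylpropanal | COc1cc(OC)c(CC=C(C)C)c(O[C@H](c2ccccc2)CC=O)c1 | intermediate |
| 11 | (2S,4R)-5,7-dimethoxy-8-prenylflavan-4-ol | COc1cc(OC)c2c(c1CC=C(C)C)O[C@H](c1ccccc1)C[C@H]2O | target |

## Summary
Total step count: 6
Longest linear sequence: 5 (Steps 1, 3, 4, 5, 6)

**Three steps most likely to fail**

1. **Step 6.**
   - Risks: the diastereomer ratio may be low or reversed, for example through Al chelation between O4 and the 5-OMe. Retro-oxa-Michael to cinnamaldehyde plus 3 is possible. The product alkoxide may ionise, giving flav-3-ene, dimers or C4 methylation.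
   - Fallback: set C4 by hydride addition and SN2 inversion instead of C–C bond formation. Oxidise 10 to the acid (Pinnick, with 2-methyl-2-butene). Close by TFAA-mediated intramolecular Friedel–Crafts acylation to (S)-5,7-dimethoxy-8-prenylflavanone. Reduce with NaBH4 (axial hydride gives the 2,4-cis alcohol). Invert C4 by Mitsunobu reaction with 4-nitrobenzoic acid, then K2CO3/MeOH.

2. **Step 3.**
   - Risks: the hindered, very electron-rich phenoxide may C-allylate. The branched:linear ratio or ee may be eroded. The sense of induction is unconfirmed.
   - Fallback: buy the stereocentre. Mitsunobu etherification of 3 with commercial (R)-3-chloro-1-phenylpropan-1-ol proceeds with clean inversion to the (S)-ether, as in aryloxy-phenylpropylamine drug syntheses. Then CsOAc/DMF followed by K2CO3/MeOH rejoins the route at 9.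

3. **Step 1.**
   - Risks: mixtures of O-, para- and di-alkylated products, and a moderate yield.
   - Fallback: deliver the prenyl group by sigmatropy. Pd(0)-catalysed O-(1,1-dimethylallyl)ation of 1 with 2-methylbut-3-en-2-yl carbonate, then thermal aromatic Claisen rearrangement, gives only the ortho-prenyl phenol 3.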